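The route rests on cutting C3–C4 and C5–C6, which frees C4–C5 as an isopropenyl boronate. Plakortolide numbering is used: C1 is the lactone carbonyl, C3 the peroxy methine, C4 the ring-fusion carbon with methyl and lactone oxygen, C5 the 1,2-dioxane CH2, C6 the quaternary peroxy carbon. One enantioselective conjunctive cross-coupling joins C5 to an alkenyl triflate (C6 plus masked side chain) while the C1–C3 propanoate migrates from boron to C4, creating the C4 stereocentre. Its C–B bond becomes the lactone C–O bond. The precursor is a lithium isopropenyl(alkyl)boronate. Peroxidation at C6, oxa-Michael closure of the dioxane and a late olefination follow.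

Key step: step 4

Assumption: (Sp,Sp)-MandyPhos is the ferrocene bisphosphine C64H74FeN2O4P2, 1,1′-bis[bis(4-methoxy-3,5-dimethylphenyl)phosphino]-2,2′-bis[(R)-α-(dimethylamino)benzyl]ferrocene. It is taken to deliver the (R)-configured C–B centre at C4; if the sense proves opposite, the antipodal ligand is used.

Remark: C6 is created by radical oxygenation without facial bias. Both C6 epimers are expected, and the wanted one is separated after ring closure (step 7). Side-chain carbons are counted C1′–C10′ from C6.

Step 1
Reactants: 1 1-methylcyclooctene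
Product: 3 9,9-dimethoxynonan-2-one, via 8-oxononanal 2 (not isolated)
Conditions: O3, CH2Cl2/MeOH, −78 °C; Me2S, −78 °C to rt; then HC(OMe)3, CeCl3·7H2O (cat.), MeOH, rt
Reagents that add atoms: ozone [O-][O+]=O; trimethyl orthoformate COC(OC)OC
Why: Ozonolysis with reductive work-up opens the ring to keto aldehyde 2, and the cerium trichloride-catalysed acetalisation is selective for the aldehyde over the methyl ketone; no stereocentre is formed.

Step 2
Reactants: 3 9,9-dimethoxynonan-2-one
Product: 4 9,9-dimethoxynon-1-en-2-yl trifluoromethanesulfonate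
Conditions: LiN(iPr)2, THF, −78 °C; PhNTf2, −78 to 0 °C
Reagents that add atoms: N-phenylbis(trifluoromethanesulfonimide) O=S(=O)(N(c1ccccc1)S(=O)(=O)C(F)(F)F)C(F)(F)F
Why: Kinetic enolisation on the methyl side with the hindered lithium amide and O-sulfonylation (enol triflate formation) should give the terminal alkenyl triflate regioselectively; no stereocentre is formed.

Step 3
Reactants: 5 tert-butyl acrylate
Product: 6 tert-butyl 3-(4,4,5,5-tetramethyl-1,3,2-dioxaborolan-2-yl)propanoate
Conditions: B2pin2, CuCl (cat.), NaOtBu (cat.), bis[2-(diphenylphosphino)phenyl] ether (cat.), MeOH, THF, rt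
Reagents that add atoms: bis(pinacolato)diboron CC1(C)OB(OC1(C)C)B1OC(C)(C)C(C)(C)O1
Why: Copper-catalysed conjugate borylation places boron at the β-carbon (boryl transfer from the copper boryl formed from CuCl, NaOtBu and B2pin2, then protonation of the enolate by methanol); no stereocentre is formed.

Step 4
Reactants: 7 2-bromopropene; 6 tert-butyl 3-(4,4,5,5-tetramethyl-1,3,2-dioxaborolan-2-yl)propanoate; 4 9,9-dimethoxynon-1-en-2-yl trifluoromethanesulfonate
Product: 12 (5S)-5-(9,9-dimethoxy-2-methylidenenonyl)-5-methyloxolan-2-one, via isopropenyllithium 8 (not isolated), via lithium ate complex 9 (not isolated), via tertiary boronic ester 10 (not isolated), via hydroxy ester 11 (not isolated)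
Conditions: 7, t-BuLi (2 equiv), Et2O, −78 °C; 6, −78 °C to rt; then NaOTf, 4, Pd(OAc)2 (cat.), (Sp,Sp)-MandyPhos (cat.), THF, 60 °C; then 3 M NaOH, 30% H2O2, 0 °C to rt; pH 5 work-up
Reagents that add atoms: hydrogen peroxide OO
Why: Zerovalent palladium inserts into the C–O bond of triflate 4, the resulting alkenylpalladium triflate binds the isopropenyl π-bond of ate complex 9, and a metal-induced 1,2-metallate shift moves the 2-(tert-butoxycarbonyl)ethyl group (C3) from boron to C4 anti to palladium while C5 binds the metal; reductive elimination then forms C5–C6 and gives tertiary boronic ester 10, so both bonds arise in one catalytic cycle. The closest known reaction type is the enantioselective conjunctive cross-coupling of α-substituted alkenyl boron ate complexes with aryl and alkenyl triflates, which gives tertiary boronic esters. No ring closes in the carbon–carbon bond-forming event; after stereoretentive oxidation of the C–B bond, the C4 alkoxide of 11 closes the γ-lactone by 5-exo-trig attack on the tert-butyl ester. The C4 stereocentre is controlled by the chiral ferrocene bisphosphine on palladium, which selects the enantiotopic face of the isopropenyl group, and it is carried into the C–O bond with retention. The step needs the metallate shift to outrun direct Suzuki–Miyaura transfer of the isopropenyl group and needs bond formation at the CH2 terminus; the halide-free triflate electrophile, the unhindered methylene terminus and the good migratory aptitude of the primary alkyl group should secure both.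

Step 5
Reactants: 12 (5S)-5-(9,9-dimethoxy-2-methylidenenonyl)-5-methyloxolan-2-one
Product: 15 (5R)-5-(9,9-dimethoxy-2-methylidenenonyl)-5-methylfuran-2(5H)-one, via phenylselanyl lactone 13 (not isolated), via selenoxide 14 (not isolated)
Conditions: LiN(iPr)2, THF, −78 °C; PhSeBr; then 30% H2O2, pyridine, CH2Cl2, 0 °C to rt
Reagents that add atoms: none
Why: α-Selenenylation of the lactone enolate, oxidation and selenoxide syn-elimination introduce the C2=C3 double bond; only C3 carries a β-hydrogen, so the endocyclic butenolide is the only possible alkene and C4 is untouched.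

Step 6
Reactants: 15 (5R)-5-(9,9-dimethoxy-2-methylidenenonyl)-5-methylfuran-2(5H)-one
Product: 16 (5R)-5-{9,9-dimethoxy-2-methyl-2-[(triethylsilyl)peroxy]nonyl}-5-methylfuran-2(5H)-one (both C6 epimers)
Conditions: Co(acac)2 (cat.), O2 (1 atm), Et3SiH, ClCH2CH2Cl, rt
Reagents that add atoms: dioxygen O=O; triethylsilane CC[SiH](CC)CC
Why: Isayama–Mukaiyama hydroperoxysilylation: Markovnikov hydrogen-atom transfer to the electron-rich 1,1-disubstituted alkene gives the tertiary C6 radical, which captures O2 and is silylated, while the hindered, electron-poor butenolide alkene should react more slowly; C6 forms without useful facial bias, so both epimers are carried on together.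

Step 7
Reactants: 16 (5R)-5-{9,9-dimethoxy-2-methyl-2-[(triethylsilyl)peroxy]nonyl}-5-methylfuran-2(5H)-one
Product: 18 (3S,4aR,7aR)-3-(7,7-dimethoxyheptyl)-3,4a-dimethyltetrahydrofuro[3,2-c][1,2]dioxin-6(3H)-one, via hydroperoxide 17 (not isolated)
Conditions: HCl (cat.), MeOH, 0 °C; then Et2NH (cat.), CF3CH2OH, rt; chromatographic removal of the C6 epimer
Reagents that add atoms: none
Why: Methanolysis of the O–Si bond frees hydroperoxide 17, whose base-catalysed 6-exo-trig oxa-Michael addition to C3 of the butenolide closes the 1,2-dioxane; the short tether allows only the cis-fused bicycle, so C3 is set by C4 (substrate control), and the (6S) epimer 18 is separated from its C6 diastereomer at this rigid stage.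

Step 8
Reactants: 18 (3S,4aR,7aR)-3-(7,7-dimethoxyheptyl)-3,4a-dimethyltetrahydrofuro[3,2-c][1,2]dioxin-6(3H)-one
Product: 19 7-[(3S,4aR,7aR)-3,4a-dimethyl-6-oxohexahydrofuro[3,2-c][1,2]dioxin-3-yl]heptanal
Conditions: 1 M HCl, THF, rt
Reagents that add atoms: water O
Why: Acid-catalysed acetal hydrolysis unmasks the aldehyde; the dialkyl peroxide and the lactone should be stable to dilute aqueous acid and no stereocentre is affected.

Step 9
Reactants: 19 7-[(3S,4aR,7aR)-3,4a-dimethyl-6-oxohexahydrofuro[3,2-c][1,2]dioxin-3-yl]heptanal; 20 diethyl [(2E)-3-phenylprop-2-en-1-yl]phosphonate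
Product: 21 plakortolide Q
Conditions: 20, LiN(SiMe3)2, THF, −78 °C; then 19, −78 to 0 °C
Reagents that add atoms: none
Why: Horner–Wadsworth–Emmons olefination with the preformed allylic phosphonate anion should form the C7′=C8′ alkene with E geometry (the styryl alkene stays E), and low temperature with one equivalent of anion limits enolisation of the β-peroxy lactone; no stereocentre is touched.

Compound list

1 | 1-methylcyclooctene | CC1=CCCCCCC1 | starting material
2 | 8-oxononanal | CC(=O)CCCCCCC=O | intermediate
3 | 9,9-dimethoxynonan-2-one | CC(=O)CCCCCCC(OC)OC | intermediate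
4 | 9,9-dimethoxynon-1-en-2-yl trifluoromethanesulfonate | C=C(OS(=O)(=O)C(F)(F)F)CCCCCCC(OC)OC | intermediate
5 | tert-butyl acrylate | C=CC(=O)OC(C)(C)C | starting material
6 | tert-butyl 3-(4,4,5,5-tetramethyl-1,3,2-dioxaborolan-2-yl)propanoate | CC(C)(C)OC(=O)CCB1OC(C)(C)C(C)(C)O1 | intermediate
7 | 2-bromopropene | C=C(C)Br | starting material
8 | isopropenyllithium (prop-1-en-2-yllithium) | [Li]C(C)=C | intermediate
9 | lithium [3-(tert-butoxy)-3-oxopropyl](prop-1-en-2-yl)(pinacolato)borate | [Li+].C=C(C)[B-]1(CCC(=O)OC(C)(C)C)OC(C)(C)C(C)(C)O1 | intermediate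
10 | tert-butyl (4R)-13,13-dimethoxy-4-methyl-6-methylidene-4-(4,4,5,5-tetramethyl-1,3,2-dioxaborolan-2-yl)tridecanoate | C=C(CCCCCCC(OC)OC)C[C@](C)(CCC(=O)OC(C)(C)C)B1OC(C)(C)C(C)(C)O1 | intermediate
11 | tert-butyl (4S)-4-hydroxy-13,13-dimethoxy-4-methyl-6-methylidenetridecanoate | C=C(CCCCCCC(OC)OC)C[C@](C)(CCC(=O)OC(C)(C)C)O | intermediate
12 | (5S)-5-(9,9-dimethoxy-2-methylidenenonyl)-5-methyloxolan-2-one | C=C(CCCCCCC(OC)OC)C[C@@]1(C)OC(=O)CC1 | intermediate
13 | (5R)-5-(9,9-dimethoxy-2-methylidenenonyl)-5-methyl-3-(phenylselanyl)oxolan-2-one (epimers at the selenium-bearing carbon) | C=C(CCCCCCC(OC)OC)C[C@@]1(C)OC(=O)C([Se]c2ccccc2)C1 | intermediate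
14 | selenoxide of 13, (5R)-5-(9,9-dimethoxy-2-methylidenenonyl)-5-methyl-3-(phenylseleninyl)oxolan-2-one | C=C(CCCCCCC(OC)OC)C[C@@]1(C)OC(=O)C([Se](=O)c2ccccc2)C1 | intermediate
15 | (5R)-5-(9,9-dimethoxy-2-methylidenenonyl)-5-methylfuran-2(5H)-one | C=C(CCCCCCC(OC)OC)C[C@@]1(C)OC(=O)C=C1 | intermediate
16 | (5R)-5-{9,9-dimethoxy-2-methyl-2-[(triethylsilyl)peroxy]nonyl}-5-methylfuran-2(5H)-one, both epimers at the peroxy carbon | CC(CCCCCCC(OC)OC)(OO[Si](CC)(CC)CC)C[C@@]1(C)OC(=O)C=C1 | intermediate
17 | (5R)-5-(2-hydroperoxy-9,9-dimethoxy-2-methylnonyl)-5-methylfuran-2(5H)-one, both epimers at the peroxy carbon | CC(CCCCCCC(OC)OC)(OO)C[C@@]1(C)OC(=O)C=C1 | intermediate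
18 | (3S,4aR,7aR)-3-(7,7-dimethoxyheptyl)-3,4a-dimethyltetrahydrofuro[3,2-c][1,2]dioxin-6(3H)-one | C[C@]1(CCCCCCC(OC)OC)C[C@@]2(C)OC(=O)C[C@H]2OO1 | intermediate
19 | 7-[(3S,4aR,7aR)-3,4a-dimethyl-6-oxohexahydrofuro[3,2-c][1,2]dioxin-3-yl]heptanal | C[C@]1(CCCCCCC=O)C[C@@]2(C)OC(=O)C[C@H]2OO1 | intermediate
20 | diethyl [(2E)-3-phenylprop-2-en-1-yl]phosphonate | CCOP(=O)(OCC)C/C=C/c1ccccc1 | starting material
21 | plakortolide Q, (3S,4aR,7aR)-3,4a-dimethyl-3-[(7E,9E)-10-phenyldeca-7,9-dien-1-yl]tetrahydrofuro[3,2-c][1,2]dioxin-6(3H)-one | C[C@]1(CCCCCC/C=C/C=C/c2ccccc2)C[C@@]2(C)OC(=O)C[C@H]2OO1 | target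

Total step count: 9. Longest linear sequence: 8 steps (steps 1, 2, 4, 5, 6, 7, 8, 9).

Steps most likely to fail

First, step 4. The isopropenyl group may be transferred directly from boron to palladium (Suzuki–Miyaura pathway) instead of undergoing the metallate shift, and the hindered α-substituted alkene may bind with poor facial discrimination. The fallback sets out from triflate 4 and forms C4–C5 instead. Palladium-catalysed coupling of 4 with IZnCH2B(pin) (Pd(PPh3)4, THF) gives the allylboronate 2-(9,9-dimethoxy-2-methylidenenonyl)-4,4,5,5-tetramethyl-1,3,2-dioxaborolane F1. Copper-catalysed enantioselective allylboration of commercial tert-butyl levulinate with F1 (CuF(PPh3)3, chiral 1,2-bis(2,5-diisopropylphospholano)benzene, La(OiPr)3, DMF, −40 °C, ligand enantiomer chosen for the (4S) alcohol) gives hydroxy ester 11, which lactonises to 12, where the route is rejoined.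

Second, step 6. Hydrogen-atom transfer may also reach the butenolide double bond, the peroxyl intermediate may be reduced to the tertiary alcohol, and no facial discrimination at C6 is expected.

Third, step 9. The phosphonate anion may deprotonate the lactone and open the dioxane by retro-oxa-Michael elimination, and the E selectivity may be incomplete. The fallback sets out from aldehyde 19 and avoids carbanions. BF3·OEt2-mediated allylation with trimethyl(1-phenylallyl)silane (CH2Cl2, −78 °C, SE2′ attack through the CH2 terminus) gives the homoallylic alcohol (3S,4aR,7aR)-3-[(9E)-7-hydroxy-10-phenyldec-9-en-1-yl]-3,4a-dimethyltetrahydrofuro[3,2-c][1,2]dioxin-6(3H)-one F2 as a mixture of carbinol epimers. Syn-dehydration with the Burgess reagent (toluene, 50 °C) towards the allylic CH2 should form the conjugated (7E,9E)-diene and arrive at 21.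

Further compounds

F1 | step 4 | 2-(9,9-dimethoxy-2-methylidenenonyl)-4,4,5,5-tetramethyl-1,3,2-dioxaborolane | C=C(CCCCCCC(OC)OC)CB1OC(C)(C)C(C)(C)O1
F2 | step 9 | (3S,4aR,7aR)-3-[(9E)-7-hydroxy-10-phenyldec-9-en-1-yl]-3,4a-dimethyltetrahydrofuro[3,2-c][1,2]dioxin-6(3H)-one | C[C@]1(CCCCCCC(O)C/C=C/c2ccccc2)C[C@@]2(C)OC(=O)C[C@H]2OO1
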